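The route rests on splitting ring A into a vinylketene and an alkyne. Ring A, the formyl-bearing benzoate ring, is a resorcinol mono-aryl ether: hydroxyl carbon and ether carbon are meta, the formyl carbon lies between them and the carboxyl carbon adjoins the ether carbon. A vinylketene adding to an alkynyl ether produces exactly this pattern, so one light-then-heat cascade should form ring A and three C–C bonds on a ring B alkynyl ether whose hindered aryl–oxygen bond already exists. The partners are diazo keto ester 15 and chromanone alkynyl ether 10 carrying the formyl group as an acetal; acid unmasking and lactonisation of ring C finish.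

Key step: step 9

Remark: ring A is the formyl-bearing benzoate ring, ring B the arene fused to the pyranone, ring C the seven-membered ether-lactone and ring D the dimethylpyranone; 2,2-diethoxyacetaldehyde 7 is assumed to be purchasable, and the target has no stereocentre.

Step 1
Reactants: 1 2',4'-dihydroxy-6'-methylacetophenone
Product: 3 2',4',5'-trihydroxy-6'-methylacetophenone, via aryl potassium sulfate 2 (not isolated)
Conditions: K2S2O8, aq NaOH, 0 to 20 °C; then aq HCl, 90 °C
Reagents that add atoms: potassium peroxodisulfate, [K+].[K+].[O-]S(=O)(=O)OOS(=O)(=O)[O-]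
Why: Elbs persulfate oxidation: the phenolate of 1 should attack the peroxide oxygen through C5', the only free carbon para to a phenolate oxygen (the carbon para to the 4'-oxygen carries the acetyl group), and acid hydrolysis of aryl sulfate 2 then frees the new hydroxyl, unreacted 1 being extracted beforehand for recycling.

Step 2
Reactants: 3 2',4',5'-trihydroxy-6'-methylacetophenone
Product: 4 2',5'-dihydroxy-4'-(methoxymethoxy)-6'-methylacetophenone
Conditions: MOMCl (1.05 equiv), iPr2NEt, CH2Cl2, 0 °C
Reagents that add atoms: chloromethyl methyl ether, COCCl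
Why: Williamson-type O-alkylation that should pick the 4'-hydroxyl, the most acidic (para to the acetyl group) and least hindered one, while the 2'-hydroxyl is locked in a hydrogen bond to the carbonyl oxygen and the 5'-hydroxyl lies meta to the acetyl group between a methyl group and an oxygen.

Step 3
Reactants: 4 2',5'-dihydroxy-4'-(methoxymethoxy)-6'-methylacetophenone
Product: 6 6-hydroxy-7-(methoxymethoxy)-2,2,5-trimethylchroman-4-one, via hydroxyaryl enone 5 (not isolated)
Conditions: acetone (excess), pyrrolidine, EtOH, reflux, under Ar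
Reagents that add atoms: acetone, CC(C)=O
Why: Kabbe condensation: pyrrolidine-mediated aldol condensation of the acetyl group with acetone should give enone 5, to which the ortho hydroxyl adds in a 6-endo-trig oxa-Michael closure of ring D, the other free hydroxyl being out of reach and the methoxymethyl ether stable to the amine.

Step 4
Reactants: 7 2,2-diethoxyacetaldehyde
Product: 8 1,1-dibromo-3,3-diethoxyprop-1-ene
Conditions: CBr4, PPh3, Et3N, CH2Cl2, 0 °C
Reagents that add atoms: tetrabromomethane, BrC(Br)(Br)Br
Why: Ramirez dibromoolefination (first half of the Corey–Fuchs sequence) of an unhindered aldehyde, with Et3N present so that the bromophosphonium by-product cannot cleave the acetal.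

Step 5
Reactants: 6 6-hydroxy-7-(methoxymethoxy)-2,2,5-trimethylchroman-4-one; 8 1,1-dibromo-3,3-diethoxyprop-1-ene
Product: 9 6-{[(1Z)-1-bromo-3,3-diethoxyprop-1-en-1-yl]oxy}-7-(methoxymethoxy)-2,2,5-trimethylchroman-4-one
Conditions: CuI (10 mol %), 2,2'-bipyridine (20 mol %), K3PO4, PhMe, 110 °C
Reagents that add atoms: none
Why: Copper-catalysed Ullmann-type C–O coupling of a phenol with a 1,1-dibromoalkene, a known reaction that stops at the bromo enol ether; the C–Br bond trans to the acetal-bearing carbon should react, which gives the Z isomer, and bond formation at a slim sp2 carbon should tolerate the two ortho substituents of phenol 6.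

Step 6
Reactants: 9 6-{[(1Z)-1-bromo-3,3-diethoxyprop-1-en-1-yl]oxy}-7-(methoxymethoxy)-2,2,5-trimethylchroman-4-one
Product: 10 6-[(3,3-diethoxyprop-1-yn-1-yl)oxy]-7-(methoxymethoxy)-2,2,5-trimethylchroman-4-one
Conditions: KOtBu (2.2 equiv), 1,4-dioxane, 20 °C
Reagents that add atoms: none
Why: E2 dehydrobromination of the bromo enol ether, in which hydrogen and bromine are anti across the double bond, is the established second half of this alkynyl ether synthesis; acetal and methoxymethyl ether are inert to base and the chromanone should only enolise reversibly.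

Step 7
Reactants: 11 tert-butyl acetate; 12 methacryloyl chloride
Product: 14 tert-butyl 4-methyl-3-oxopent-4-enoate, via lithium enolate 13 (not isolated)
Conditions: 11 (2.1 equiv), LiN(SiMe3)2 (2.1 equiv), THF, −78 °C; then 12 (1 equiv), −78 °C; cold dilute acid quench
Reagents that add atoms: none
Why: Crossed Claisen acylation of an ester enolate by an acid chloride: 1,2-attack on the acyl chloride should outrun conjugate addition, and the second equivalent of enolate 13 deprotonates keto ester 14 as it forms, which shields its isopropenyl ketone until the quench.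

Step 8
Reactants: 14 tert-butyl 4-methyl-3-oxopent-4-enoate
Product: 15 tert-butyl 2-diazo-4-methyl-3-oxopent-4-enoate
Conditions: 4-acetamidobenzenesulfonyl azide, Et3N, MeCN, 0 to 20 °C
Reagents that add atoms: 4-acetamidobenzenesulfonyl azide, CC(=O)Nc1ccc(cc1)S(=O)(=O)N=[N+]=[N-]
Why: Regitz diazo transfer from a sulfonyl azide to the doubly activated methylene group of a β-keto ester under mild amine base.

Step 9
Reactants: 10 6-[(3,3-diethoxyprop-1-yn-1-yl)oxy]-7-(methoxymethoxy)-2,2,5-trimethylchroman-4-one; 15 tert-butyl 2-diazo-4-methyl-3-oxopent-4-enoate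
Product: 20 tert-butyl 3-(diethoxymethyl)-4-hydroxy-2-{[7-(methoxymethoxy)-2,2,5-trimethyl-4-oxochroman-6-yl]oxy}-6-methylbenzoate, via vinylketene 16 (not isolated), via cyclobutenone 17 (not isolated), via dienylketene 18 (not isolated), via cyclohexadienone 19 (not isolated)
Conditions: 15 (3 equiv, in portions), hν (254 nm, quartz), degassed CH2Cl2, 20 °C; then PhMe, 90 °C
Reagents that add atoms: none
Why: Light expels N2 from 15 and Wolff rearrangement, with the isopropenyl group migrating to the carbene carbon, gives vinylketene 16; the acetal-bearing carbon of 10 (the nucleophilic end of the alkynyl ether) bonds to the ketene carbonyl carbon and the oxygen-bearing carbon to the ketene α-carbon in a [2+2] addition, giving cyclobutenone 17. Heating then opens 17 reversibly in a conrotatory four-electron process to dienylketene 18, ring A closes by disrotatory six-electron electrocyclisation between the ketene carbon and the methylene terminus (the third C–C bond) to dienone 19, and enolisation gives phenol 20. The closest known reaction type is the Danheiser benzannulation in its photochemical Wolff form, established for vinylketenes from unsaturated diazo ketones with alkoxy- and siloxyalkynes; this exact pairing of an alkoxycarbonyl-substituted vinylketene with an aryl alkynyl ether is untried. No stereocentre is kept: the quaternary carbon of 17 is racemic and is lost on ring opening. Two selectivities are needed: the regiochemistry of the [2+2] step is set by donation from the ether oxygen, which makes the acetal-bearing carbon the nucleophile, and [2+2] addition should outrun hetero-[4+2] addition because an ester carbonyl, already engaged in alkoxy resonance, is a reluctant heterodiene terminus. Irradiation at 254 nm with 15 in excess should let the diazo chromophore take most of the light from the ring B aryl ketone, the aryl alkynyl ether has no hydrogen placed for retro-ene loss of an alkene on heating, and heating only after the ketene is spent should keep phenol 20 from being acylated.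

Step 10
Reactants: 20 tert-butyl 3-(diethoxymethyl)-4-hydroxy-2-{[7-(methoxymethoxy)-2,2,5-trimethyl-4-oxochroman-6-yl]oxy}-6-methylbenzoate
Product: 21 3-formyl-4-hydroxy-2-[(7-hydroxy-2,2,5-trimethyl-4-oxochroman-6-yl)oxy]-6-methylbenzoic acid
Conditions: CF3CO2H, CH2Cl2, H2O, anisole, 0 to 20 °C
Reagents that add atoms: water, O
Why: Acidolysis in one operation: the tert-butyl ester should lose 2-methylpropene, the acetal should hydrolyse with the added water and the methoxymethyl ether should be cleaved, anisole trapping the cations, while formyl and carboxyl groups are meta on ring A and so cannot form a lactol.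

Step 11
Reactants: 21 3-formyl-4-hydroxy-2-[(7-hydroxy-2,2,5-trimethyl-4-oxochroman-6-yl)oxy]-6-methylbenzoic acid
Product: 23 Mollicellin A, via mixed anhydride 22 (not isolated)
Conditions: (CF3CO)2O, CH2Cl2, 0 to 20 °C; aq NaHCO3 work-up
Reagents that add atoms: none
Why: Lactonisation through a mixed trifluoroacetic anhydride, a standard activation for hindered benzoic acids and a known ring closure in depsidone synthesis: the ring B hydroxyl next to the diaryl ether oxygen should attack the acyl carbon to close seven-membered ring C, the ring A hydroxyl being para to the carboxyl and out of reach, and the bicarbonate wash should cleave any aryl trifluoroacetate.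

Compound list
1 | 2',4'-dihydroxy-6'-methylacetophenone | CC(=O)c1c(C)cc(O)cc1O | starting material
2 | potassium 3-acetyl-4,6-dihydroxy-2-methylphenyl sulfate | CC(=O)c1c(C)c(OS(=O)(=O)[O-])c(O)cc1O.[K+] | intermediate
3 | 2',4',5'-trihydroxy-6'-methylacetophenone | CC(=O)c1c(C)c(O)c(O)cc1O | intermediate
4 | 2',5'-dihydroxy-4'-(methoxymethoxy)-6'-methylacetophenone | CC(=O)c1c(C)c(O)c(OCOC)cc1O | intermediate
5 | 1-[3,6-dihydroxy-4-(methoxymethoxy)-2-methylphenyl]-3-methylbut-2-en-1-one | CC(C)=CC(=O)c1c(C)c(O)c(OCOC)cc1O | intermediate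
6 | 6-hydroxy-7-(methoxymethoxy)-2,2,5-trimethylchroman-4-one | Cc1c(O)c(OCOC)cc2OC(C)(C)CC(=O)c12 | intermediate
7 | 2,2-diethoxyacetaldehyde | CCOC(OCC)C=O | starting material
8 | 1,1-dibromo-3,3-diethoxyprop-1-ene | CCOC(OCC)C=C(Br)Br | intermediate
9 | 6-{[(1Z)-1-bromo-3,3-diethoxyprop-1-en-1-yl]oxy}-7-(methoxymethoxy)-2,2,5-trimethylchroman-4-one | CCOC(OCC)/C=C(\Br)Oc1c(OCOC)cc2OC(C)(C)CC(=O)c2c1C | intermediate
10 | 6-[(3,3-diethoxyprop-1-yn-1-yl)oxy]-7-(methoxymethoxy)-2,2,5-trimethylchroman-4-one | CCOC(OCC)C#COc1c(OCOC)cc2OC(C)(C)CC(=O)c2c1C | intermediate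
11 | tert-butyl acetate | CC(=O)OC(C)(C)C | starting material
12 | methacryloyl chloride | CC(=C)C(=O)Cl | starting material
13 | lithium 1-(tert-butoxy)ethen-1-olate | [Li+].[O-]C(=C)OC(C)(C)C | intermediate
14 | tert-butyl 4-methyl-3-oxopent-4-enoate | CC(=C)C(=O)CC(=O)OC(C)(C)C | intermediate
15 | tert-butyl 2-diazo-4-methyl-3-oxopent-4-enoate | CC(=C)C(=O)C(=[N+]=[N-])C(=O)OC(C)(C)C | intermediate
16 | tert-butyl 3-methyl-2-(oxomethylidene)but-3-enoate | CC(=C)C(=C=O)C(=O)OC(C)(C)C | intermediate
17 | tert-butyl 3-(diethoxymethyl)-2-{[7-(methoxymethoxy)-2,2,5-trimethyl-4-oxochroman-6-yl]oxy}-4-oxo-1-(prop-1-en-2-yl)cyclobut-2-ene-1-carboxylate (racemic) | CCOC(OCC)C1=C(Oc2c(OCOC)cc3OC(C)(C)CC(=O)c3c2C)C(C(C)=C)(C(=O)OC(C)(C)C)C1=O | intermediate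
18 | tert-butyl (2Z)-4-(diethoxymethyl)-3-{[7-(methoxymethoxy)-2,2,5-trimethyl-4-oxochroman-6-yl]oxy}-5-oxo-2-(prop-1-en-2-yl)penta-2,4-dienoate | CCOC(OCC)C(=C=O)/C(Oc1c(OCOC)cc2OC(C)(C)CC(=O)c2c1C)=C(\C(C)=C)C(=O)OC(C)(C)C | intermediate
19 | tert-butyl 5-(diethoxymethyl)-6-{[7-(methoxymethoxy)-2,2,5-trimethyl-4-oxochroman-6-yl]oxy}-2-methyl-4-oxocyclohexa-1,5-diene-1-carboxylate | CCOC(OCC)C1=C(Oc2c(OCOC)cc3OC(C)(C)CC(=O)c3c2C)C(C(=O)OC(C)(C)C)=C(C)CC1=O | intermediate
20 | tert-butyl 3-(diethoxymethyl)-4-hydroxy-2-{[7-(methoxymethoxy)-2,2,5-trimethyl-4-oxochroman-6-yl]oxy}-6-methylbenzoate | Cc1cc(O)c(C(OCC)OCC)c(Oc2c(OCOC)cc3OC(C)(C)CC(=O)c3c2C)c1C(=O)OC(C)(C)C | intermediate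
21 | 3-formyl-4-hydroxy-2-[(7-hydroxy-2,2,5-trimethyl-4-oxochroman-6-yl)oxy]-6-methylbenzoic acid | Cc1cc(O)c(C=O)c(Oc2c(O)cc3OC(C)(C)CC(=O)c3c2C)c1C(=O)O | intermediate
22 | 3-formyl-4-hydroxy-2-[(7-hydroxy-2,2,5-trimethyl-4-oxochroman-6-yl)oxy]-6-methylbenzoic trifluoroacetic anhydride | Cc1cc(O)c(C=O)c(Oc2c(O)cc3OC(C)(C)CC(=O)c3c2C)c1C(=O)OC(=O)C(F)(F)F | intermediate
23 | Mollicellin A | Cc1cc(O)c(C=O)c2c1C(=O)Oc1cc3c(c(C)c1O2)C(=O)CC(C)(C)O3 | target

Total step count: 11. Longest linear sequence: 8 steps (steps 1, 2, 3, 5, 6, 9, 10, 11, from 1 to 23).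

Steps most likely to fail

Step 9. The ketene may be consumed by hetero-[4+2] addition through its ester carbonyl or by self-condensation before the weakly nucleophilic aryl alkynyl ether captures it, and light absorbed by the ring B ketone may divert the diazo ester into triplet carbene chemistry. The fallback gives up the annulation and brings ring A in preformed; it sets out from 6 and comes back at 21. Commercial 4-bromo-2-fluoro-6-methylbenzoic acid would be deprotonated between fluorine and bromine (LiN(iPr)2, 2.2 equiv, THF, −78 °C) and formylated with DMF to give 4-bromo-2-fluoro-3-formyl-6-methylbenzoic acid F1. Esterification with tert-butyl 2,2,2-trichloroacetimidate (cat. BF3·OEt2) would give tert-butyl 4-bromo-2-fluoro-3-formyl-6-methylbenzoate F2. Nucleophilic aromatic substitution by phenol 6 (K2CO3, DMF, 70 °C) at the fluorine-bearing carbon, which is activated by the ortho formyl and ortho ester groups, would give the bromo diaryl ether F3. Palladium-catalysed hydroxylation of the bromide (Pd2(dba)3, tBuXPhos, KOH, 1,4-dioxane/H2O, 80 °C) would give the ring A phenol F4. The acid treatment of step 10 would then convert F4 into 21.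

Step 5. Coupling at the doubly ortho-substituted phenol may be slower than base-induced dehydrobromination of 8 to a labile bromoalkyne, so that 8 is lost before the C–O bond forms. The fallback makes the C–O bond by alkylation at an sp3 carbon and creates the triple bond afterwards; it sets out from 6 and comes back at 10. Commercial 1,1-diethoxypropan-2-one would be brominated at the methyl group (Br2, EtOH, 0 °C) to 3-bromo-1,1-diethoxypropan-2-one F5. Phenol 6 would be alkylated with it (K2CO3, acetone, 50 °C) to the aryloxy ketone F6. Deprotonation at the more acidic aryloxy-substituted methylene (LiN(SiMe3)2, 1.05 equiv, THF, −78 °C) and trapping of the chelated enolate with PhNTf2 would give the Z enol triflate F7. KOtBu (THF, −78 °C) would then eliminate triflate anti to the vinyl hydrogen and give 10.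

Step 1. Over-oxidation of the electron-rich dihydroxyphenolate and incomplete conversion may leave little triol after the persulfate oxidation. The fallback introduces the oxygen by halogenation and C–O coupling; it sets out from 1 and comes back at 4. The unchelated hydroxyl of 1 would be protected (MOMCl, iPr2NEt, CH2Cl2) to give 2'-hydroxy-4'-(methoxymethoxy)-6'-methylacetophenone F8. Bromination with NBS (MeCN, 0 °C), expected mainly para to the free phenol, would give 5'-bromo-2'-hydroxy-4'-(methoxymethoxy)-6'-methylacetophenone F9. Palladium-catalysed hydroxylation (Pd2(dba)3, tBuXPhos, KOH, 1,4-dioxane/H2O, 80 °C) would then give 4.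

Further compounds
F1 | step 9 | 4-bromo-2-fluoro-3-formyl-6-methylbenzoic acid | Cc1cc(Br)c(C=O)c(F)c1C(=O)O
F2 | step 9 | tert-butyl 4-bromo-2-fluoro-3-formyl-6-methylbenzoate | Cc1cc(Br)c(C=O)c(F)c1C(=O)OC(C)(C)C
F3 | step 9 | tert-butyl 4-bromo-3-formyl-2-{[7-(methoxymethoxy)-2,2,5-trimethyl-4-oxochroman-6-yl]oxy}-6-methylbenzoate | Cc1cc(Br)c(C=O)c(Oc2c(OCOC)cc3OC(C)(C)CC(=O)c3c2C)c1C(=O)OC(C)(C)C
F4 | step 9 | tert-butyl 3-formyl-4-hydroxy-2-{[7-(methoxymethoxy)-2,2,5-trimethyl-4-oxochroman-6-yl]oxy}-6-methylbenzoate | Cc1cc(O)c(C=O)c(Oc2c(OCOC)cc3OC(C)(C)CC(=O)c3c2C)c1C(=O)OC(C)(C)C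
F5 | step 5 | 3-bromo-1,1-diethoxypropan-2-one | CCOC(OCC)C(=O)CBr
F6 | step 5 | 6-(3,3-diethoxy-2-oxopropoxy)-7-(methoxymethoxy)-2,2,5-trimethylchroman-4-one | CCOC(OCC)C(=O)COc1c(OCOC)cc2OC(C)(C)CC(=O)c2c1C
F7 | step 5 | (1Z)-3,3-diethoxy-1-{[7-(methoxymethoxy)-2,2,5-trimethyl-4-oxochroman-6-yl]oxy}prop-1-en-2-yl trifluoromethanesulfonate | CCOC(OCC)/C(OS(=O)(=O)C(F)(F)F)=C/Oc1c(OCOC)cc2OC(C)(C)CC(=O)c2c1C
F8 | step 1 | 2'-hydroxy-4'-(methoxymethoxy)-6'-methylacetophenone | CC(=O)c1c(C)cc(OCOC)cc1O
F9 | step 1 | 5'-bromo-2'-hydroxy-4'-(methoxymethoxy)-6'-methylacetophenone | CC(=O)c1c(C)c(Br)c(OCOC)cc1O
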